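The readings are calculated from invented constants; noise was put on by code.

Dividing E by D is the easy step, so we take it first, on the runs below.

| setting | Monday's | Thursday's | flask |
|---|---|---|---|
| Q | 0.12 M | 0.24 M | 0.12 M |
| remark | the very flask that is asked about, followed so far | run made earlier |  |
| time |  |  | 10 h |

- Monday's (time / h: E / %, D / %): 0.333: 12.5, 32.0; 0.500: 14.8, 34.5; 0.833: 14.1, 34.8; 1.33: 12.9, 33.6; 2.50: 11.9, 30.3; 4.00: 10.7, 25.2
- Thursday's (time / h: E / %, D / %): 0.667: 14.6, 35.1; 2.00: 13.1, 31.4; 4.00: 9.7, 25.4; 5.00: 9.6, 23.0; 8.00: 6.2, 17.0; 10.0: 5.2, 14.8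

(each reading ± 0.5 percentage points)



- ratio of E to D at 4.0 min
- ratio of E to D at 50 min
- ratio of E to D at 10 h

Monday's run at 0.12 M and Thursday's at 0.24 M read 25.2% and 25.4% of D at 4.00 h, so we pool them. Summed E over summed D, from 0.500 h on in Monday's run and over all of Thursday's, gives 0.402, which we call the plateau ratio, the split between E and D as read over those readings.

Two readings seem not to go together: Monday's ratio already stands at 0.391 after 19.98 min, while Thursday's D falls from 31.4% to 14.8% between 2.00 h and 10.0 h, a half-life of 7.37 h. How can a mixture drain and keep its proportion? Follow one molecule: at each fork it crosses between D and E or leaves the pair. Because the split is reached in a time far shorter than the drain, we reckon it crosses many times before leaving, so the pair drains as one pool, a quasi-equilibrium. Thursday's last ratio, 0.351, rests on 5.2% of E with a scatter of 0.5 percentage points.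

So we commit to 0.402 at 50 min and 10 h in this flask, and, supposing E is reached through D, to something lower at 4.0 min, without a number. The forecast says 0.4, 0.405 and 0.37, so it differs from us at both ends: at 4.0 min it stands level with the plateau ratio where we go lower, and at 10 h it stands lower than we do, where “the ratio sags late”.

The flask gives 0.297, 0.410 and 0.411, the first lower than the plateau ratio.

    Q → G (k = 0.0129 s⁻¹)
    G ⇌ L (K = 1.02, k = 0.00537 s⁻¹)
    G ⇌ J (K = 0.441, k = 0.00256 s⁻¹)
    J ⇌ Z (K = 1.19, k = 0.00376 s⁻¹)
    L ⇌ D (K = 2.53, k = 0.00345 s⁻¹)
    D ⇌ E (K = 0.410, k = 0.00883 s⁻¹)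
    J → X (k = 4.73 × 10⁻⁴ s⁻¹)

D turns into E with a half-life of 1.31 min by this forward step alone, against 6.72 h for the slowest mode of the whole flask at 10.0 h, and there the plateau ratio times the 13.9% of D gives 5.59% of E, where 5.72% stands. In the neighbouring flask charged with 0.072 M of Q, the same product on its 13.9% of D gives 5.59%, and it holds 5.72% of E at 10.0 h.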